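**Plan**

- Retrosynthesis: the two acetates come off first (C3–O, C13–O). The butenolide is then cut at C11–C12 and C6–C7 (and at the lactone C12–O bond) to CO and the acyclic epoxy ynal 21. Ynal 21 is cut at C9–C10 into vinyl iodide 11 and alkyl iodide 16, and 11 is cut at C2–C3 back to enal 3.
- Enabling feature: the lactone ring O–C6–C7=C11–C12(=O) is the formal [2+2+1] adduct of an aldehyde (C6=O), an internal alkyne (C7≡C11) and CO (C12). C6 and C7 are adjacent members of the ten-membered carbocycle, so one annulation closes the carbocycle and the butenolide together.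
- Forward order: the C1–C6 chain piece and the C7–C13 piece are made separately and joined at C9–C10. The epoxide is put on the open chain, both rings are formed in step 12, and the acetates go on last.
- Stereochemistry: C3 comes from a catalyst-controlled propargylation (step 2). C1 and C10 come from a Shi epoxidation (step 9). C6 is set in step 12 under control of C3. The 4E alkene comes from an E-selective Wittig reaction, and the E alkene that is later epoxidized comes from syn-hydrozirconation and a retentive coupling.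

Key step: step 12

Remark: germacrane numbering is used (ring C1–C10, C11–C13 on C7, C12 the lactone carbonyl, C14 on C10, C15 on C4), in which the target is (1R,3S,6R,10R,4E)-3,13-diacetoxy-1,10-epoxygermacra-4,7(11)-dien-12,6-olide; starting materials 1, 2, 4, 12 and 13 are taken as commercially available.

**Route**

Step 1
Reactants: 1 2-[(4-methoxybenzyl)oxy]acetaldehyde; 2 2-(triphenylphosphoranylidene)propanal
Product: 3 (2E)-4-[(4-methoxybenzyl)oxy]-2-methylbut-2-enal
Conditions: toluene, 80 °C
Reagents that add atoms: none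
Why: Wittig olefination with a stabilized formyl ylide is E-selective, which fixes the C4=C5 geometry, and the enal formed is less electrophilic than 1, so a second olefination should stay minor.

Step 2
Reactants: 3 (2E)-4-[(4-methoxybenzyl)oxy]-2-methylbut-2-enal; 4 allenylboronic acid pinacol ester
Product: 6 (2E,4S)-1-[(4-methoxybenzyl)oxy]-3-methylhept-2-en-6-yn-4-ol, via pinacol borate ester 5 (not isolated)
Conditions: (S)-TRIP [(S)-3,3'-bis(2,4,6-triisopropylphenyl)-1,1'-binaphthyl-2,2'-diyl hydrogen phosphate, 10 mol %], 4 Å MS, toluene, −20 °C; aq. NaHCO3 work-up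
Reagents that add atoms: none
Why: Brønsted acid-catalysed asymmetric propargylation, in which the allenylboronate adds by SE2' through a closed six-membered transition state organised by the chiral phosphoric acid; the (S)-acid is the antipode assigned to Si-face attack on the aldehyde, which sets C3 as S (to be confirmed by MTPA ester analysis).

Step 3
Reactants: 6 (2E,4S)-1-[(4-methoxybenzyl)oxy]-3-methylhept-2-en-6-yn-4-ol
Product: 7 tert-butyl{[(2E,4S)-1-[(4-methoxybenzyl)oxy]-3-methylhept-2-en-6-yn-4-yl]oxy}dimethylsilane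
Conditions: TBSCl, imidazole, DMF, 25 °C
Reagents that add atoms: tert-butyldimethylsilyl chloride, CC(C)(C)[Si](C)(C)Cl
Why: Standard silylation of a secondary alcohol, giving an ether that is inert to the organometallic steps and, unlike an allylic acetate, to zerovalent nickel.

Step 4
Reactants: 7 tert-butyl{[(2E,4S)-1-[(4-methoxybenzyl)oxy]-3-methylhept-2-en-6-yn-4-yl]oxy}dimethylsilane
Product: 9 tert-butyl{[(2E,4S)-1-[(4-methoxybenzyl)oxy]-3-methyloct-2-en-6-yn-4-yl]oxy}dimethylsilane, via lithium acetylide 8 (not isolated)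
Conditions: n-BuLi, THF, −78 °C; MeI, −78 to 25 °C
Reagents that add atoms: iodomethane, CI
Why: Acetylide alkylation; the alkyne C–H is by far the most acidic site, so one equivalent of base at −78 °C should leave the allylic and benzylic ether positions untouched, and the methyl group becomes C14.

Step 5
Reactants: 9 tert-butyl{[(2E,4S)-1-[(4-methoxybenzyl)oxy]-3-methyloct-2-en-6-yn-4-yl]oxy}dimethylsilane
Product: 11 tert-butyl{[(2E,4S,6E)-7-iodo-1-[(4-methoxybenzyl)oxy]-3-methylocta-2,6-dien-4-yl]oxy}dimethylsilane, via alkenylzirconocene chloride 10 (not isolated)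
Conditions: Cp2Zr(H)Cl (2.5 equiv), THF, 50 °C; then I2, 0 °C
Reagents that add atoms: iodine, II
Why: Hydrozirconation–iodination: syn addition of Zr–H, equilibration with excess hydride to the less hindered methyl-bearing carbon and iodinolysis with retention should give the (E)-2-iodoalkene, while the trisubstituted C4=C5 alkene is too hindered to react.

Step 6
Reactants: 12 tert-butyldimethyl(prop-2-yn-1-yloxy)silane; 13 oxirane
Product: 15 5-[(tert-butyldimethylsilyl)oxy]pent-3-yn-1-ol, via lithium acetylide 14 (not isolated)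
Conditions: n-BuLi, THF, −78 °C; 13, DMPU, −78 to 25 °C; H2O quench
Reagents that add atoms: none
Why: Ring opening of oxirane by a lithium acetylide in a dipolar cosolvent delivers the two-carbon unit C8–C9.

Step 7
Reactants: 15 5-[(tert-butyldimethylsilyl)oxy]pent-3-yn-1-ol
Product: 16 tert-butyl[(5-iodopent-2-yn-1-yl)oxy]dimethylsilane
Conditions: I2, PPh3, imidazole, CH2Cl2, 0 °C
Reagents that add atoms: iodine, II
Why: Appel-type iodination of a primary alcohol under neutral conditions that the silyl ether tolerates.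

Step 8
Reactants: 16 tert-butyl[(5-iodopent-2-yn-1-yl)oxy]dimethylsilane; 11 tert-butyl{[(2E,4S,6E)-7-iodo-1-[(4-methoxybenzyl)oxy]-3-methylocta-2,6-dien-4-yl]oxy}dimethylsilane
Product: 18 tert-butyl{[(2E,4S,6E)-12-[(tert-butyldimethylsilyl)oxy]-1-[(4-methoxybenzyl)oxy]-3,7-dimethyldodeca-2,6-dien-10-yn-4-yl]oxy}dimethylsilane, via alkylzinc iodide 17 (not isolated)
Conditions: 16, Zn dust (activated), LiCl, THF, 40 °C; then 11, Pd(dppf)Cl2 (5 mol %), THF/DMA, 40 °C
Reagents that add atoms: none
Why: Negishi alkyl–alkenyl cross-coupling forms C9–C10; the alkenyl iodide couples with retention, so the trisubstituted alkene is E, and the bidentate ligand disfavours β-hydride elimination of the alkylpalladium.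

Step 9
Reactants: 18 tert-butyl{[(2E,4S,6E)-12-[(tert-butyldimethylsilyl)oxy]-1-[(4-methoxybenzyl)oxy]-3,7-dimethyldodeca-2,6-dien-10-yn-4-yl]oxy}dimethylsilane
Product: 19 tert-butyl{[(2E,4S)-5-[(2R,3R)-3-{5-[(tert-butyldimethylsilyl)oxy]pent-3-yn-1-yl}-3-methyloxiran-2-yl]-1-[(4-methoxybenzyl)oxy]-3-methylpent-2-en-4-yl]oxy}dimethylsilane
Conditions: D-fructose-derived Shi ketone (0.3 equiv), KHSO5 (as Oxone), K2CO3, Bu4NHSO4 (cat.), MeCN/CH2(OMe)2/aq. Na2B4O7 buffer, 0 °C
Reagents that add atoms: potassium peroxymonosulfate (Oxone), [K+].OOS(=O)(=O)[O-]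
Why: Shi asymmetric epoxidation: the chiral dioxirane should attack the electron-rich (E)-trisubstituted alkene through the spiro transition state to give the (R,R)-epoxide (C1 and C10), whereas the other alkene is deactivated by two allylic C–O bonds and adjacent branching and the alkyne is inert.

Step 10
Reactants: 19 tert-butyl{[(2E,4S)-5-[(2R,3R)-3-{5-[(tert-butyldimethylsilyl)oxy]pent-3-yn-1-yl}-3-methyloxiran-2-yl]-1-[(4-methoxybenzyl)oxy]-3-methylpent-2-en-4-yl]oxy}dimethylsilane
Product: 20 (2E,4S)-4-[(tert-butyldimethylsilyl)oxy]-5-[(2R,3R)-3-{5-[(tert-butyldimethylsilyl)oxy]pent-3-yn-1-yl}-3-methyloxiran-2-yl]-3-methylpent-2-en-1-ol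
Conditions: DDQ, CH2Cl2/pH 7 buffer, 0 °C
Reagents that add atoms: none
Why: Oxidative cleavage of the 4-methoxybenzyl ether under buffered conditions that leave the silyl ethers and the epoxide intact.

Step 11
Reactants: 20 (2E,4S)-4-[(tert-butyldimethylsilyl)oxy]-5-[(2R,3R)-3-{5-[(tert-butyldimethylsilyl)oxy]pent-3-yn-1-yl}-3-methyloxiran-2-yl]-3-methylpent-2-en-1-ol
Product: 21 (2E,4S)-4-[(tert-butyldimethylsilyl)oxy]-5-[(2R,3R)-3-{5-[(tert-butyldimethylsilyl)oxy]pent-3-yn-1-yl}-3-methyloxiran-2-yl]-3-methylpent-2-enal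
Conditions: MnO2, CH2Cl2, 25 °C
Reagents that add atoms: none
Why: Chemoselective oxidation of the primary allylic alcohol to the (E)-enal without touching the epoxide or the alkene geometry.

Step 12
Reactants: 21 (2E,4S)-4-[(tert-butyldimethylsilyl)oxy]-5-[(2R,3R)-3-{5-[(tert-butyldimethylsilyl)oxy]pent-3-yn-1-yl}-3-methyloxiran-2-yl]-3-methylpent-2-enal
Product: 23 (1R,3S,6R,10R,4E)-3,13-bis[(tert-butyldimethylsilyl)oxy]-1,10-epoxygermacra-4,7(11)-dien-12,6-olide, via nickeladihydrofuran 22 (not isolated)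
Conditions: Ni(cod)2 (1.1 equiv), PCy3 (1.1 equiv), toluene (0.002 M, slow addition of 21), 25 °C; then CO (1 atm), 25 °C
Reagents that add atoms: carbon monoxide, [C-]#[O+]
Why: Proposed new method: zerovalent nickel binds the aldehyde (C6=O) and the alkyne (C7≡C11) and couples them by oxidative cyclization to the five-membered nickeladihydrofuran 22, which forms the C6–C7 bond and with it the ten-membered carbocycle; CO then inserts into the Ni–C11 bond (C11–C12) and C12–O reductive elimination releases the butenolide, so the net event is a macrocyclic hetero-Pauson–Khand-type [2+2+1] annulation. The closest known reaction types are the intramolecular hetero-Pauson–Khand cyclocarbonylation of 1,6- and 1,7-ynals to fused butenolides (Ru3(CO)12 catalysis, Mo(CO)6 mediation), the nickel-catalysed reductive macrocyclization of ynals and the stoichiometric carbonylation of nickeladihydrofurans to butenolides; what is new is their combination to close a medium ring. The ten-membered ring closes in the exo-dig mode (C–C bond at the tethered alkyne carbon C7, C11 exocyclic), and the lactone closes by C(acyl)–O reductive elimination from the six-membered acylnickel alkoxide. C6 is set under control of C3: with the s-trans enal (formyl H toward the C15 methyl) and the C3–H bond eclipsing C4=C5, the tether leaves C3 on the face opposite to the silyloxy group and C7 is delivered to that same face of C6=O, which for (3S) gives (6R). The step needs exo over endo (eleven-membered) cyclization, 1,2- over 1,4-coupling of the enal and cyclization over oligomerization; the fully substituted β-carbon of the enal, placement of nickel on C11 next to the inductively withdrawing C13–O bond, the bulky monophosphine, high dilution and admission of CO only after the nickelacycle has formed are meant to secure these. Silyl ethers rather than acetates at the allylic C3 and propargylic C13 oxygens avoid oxidative addition and β-oxygen elimination at nickel, and the trisubstituted epoxide is not expected to react with phosphine-ligated nickel at 25 °C without a Lewis acid.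

Step 13
Reactants: 23 (1R,3S,6R,10R,4E)-3,13-bis[(tert-butyldimethylsilyl)oxy]-1,10-epoxygermacra-4,7(11)-dien-12,6-olide
Product: 24 (1R,3S,6R,10R,4E)-1,10-epoxy-3,13-dihydroxygermacra-4,7(11)-dien-12,6-olide
Conditions: HF·pyridine, pyridine (excess), THF, 0 to 25 °C
Reagents that add atoms: none
Why: Buffered fluoride-mediated desilylation removes both allylic silyl ethers under conditions too weakly acidic to open the trisubstituted epoxide and too weakly basic to epimerize the doubly allylic C6–H.

Step 14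
Reactants: 24 (1R,3S,6R,10R,4E)-1,10-epoxy-3,13-dihydroxygermacra-4,7(11)-dien-12,6-olide
Product: 25 (1R,3S,6R,10R,4E)-3,13-diacetoxy-1,10-epoxygermacra-4,7(11)-dien-12,6-olide (CNP0294733.1)
Conditions: Ac2O, pyridine, DMAP (cat.), CH2Cl2, 0 to 25 °C
Reagents that add atoms: acetic anhydride, CC(=O)OC(C)=O
Why: Acylation of the primary and the secondary allylic alcohol in one operation, with no change at any stereocentre, completes the target.

**Compound list**

1 | 2-[(4-methoxybenzyl)oxy]acetaldehyde | COc1ccc(COCC=O)cc1 | starting material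
2 | 2-(triphenylphosphoranylidene)propanal | CC(C=O)=P(c1ccccc1)(c1ccccc1)c1ccccc1 | starting material
3 | (2E)-4-[(4-methoxybenzyl)oxy]-2-methylbut-2-enal | COc1ccc(COC/C=C(\C)C=O)cc1 | intermediate
4 | allenylboronic acid pinacol ester | C=C=CB1OC(C)(C)C(C)(C)O1 | starting material
5 | pinacol borate ester of alcohol 6 | C#CC[C@H](OB1OC(C)(C)C(C)(C)O1)/C(C)=C/COCc1ccc(OC)cc1 | intermediate
6 | (2E,4S)-1-[(4-methoxybenzyl)oxy]-3-methylhept-2-en-6-yn-4-ol | C#CC[C@H](O)/C(C)=C/COCc1ccc(OC)cc1 | intermediate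
7 | tert-butyl{[(2E,4S)-1-[(4-methoxybenzyl)oxy]-3-methylhept-2-en-6-yn-4-yl]oxy}dimethylsilane | C#CC[C@H](O[Si](C)(C)C(C)(C)C)/C(C)=C/COCc1ccc(OC)cc1 | intermediate
8 | lithium acetylide of 7 | [Li]C#CC[C@H](O[Si](C)(C)C(C)(C)C)/C(C)=C/COCc1ccc(OC)cc1 | intermediate
9 | tert-butyl{[(2E,4S)-1-[(4-methoxybenzyl)oxy]-3-methyloct-2-en-6-yn-4-yl]oxy}dimethylsilane | CC#CC[C@H](O[Si](C)(C)C(C)(C)C)/C(C)=C/COCc1ccc(OC)cc1 | intermediate
10 | (E)-alkenylzirconocene chloride from 9 (Zr on the methyl-bearing carbon) | C/C(=C\C[C@H](O[Si](C)(C)C(C)(C)C)/C(C)=C/COCc1ccc(OC)cc1)[Zr](Cl)(C1C=CC=C1)C1C=CC=C1 | intermediate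
11 | tert-butyl{[(2E,4S,6E)-7-iodo-1-[(4-methoxybenzyl)oxy]-3-methylocta-2,6-dien-4-yl]oxy}dimethylsilane | C/C(I)=C\C[C@H](O[Si](C)(C)C(C)(C)C)/C(C)=C/COCc1ccc(OC)cc1 | intermediate
12 | tert-butyldimethyl(prop-2-yn-1-yloxy)silane | C#CCO[Si](C)(C)C(C)(C)C | starting material
13 | oxirane | C1CO1 | starting material
14 | lithium acetylide of 12 | [Li]C#CCO[Si](C)(C)C(C)(C)C | intermediate
15 | 5-[(tert-butyldimethylsilyl)oxy]pent-3-yn-1-ol | OCCC#CCO[Si](C)(C)C(C)(C)C | intermediate
16 | tert-butyl[(5-iodopent-2-yn-1-yl)oxy]dimethylsilane | ICCC#CCO[Si](C)(C)C(C)(C)C | intermediate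
17 | {5-[(tert-butyldimethylsilyl)oxy]pent-3-yn-1-yl}zinc iodide | I[Zn]CCC#CCO[Si](C)(C)C(C)(C)C | intermediate
18 | tert-butyl{[(2E,4S,6E)-12-[(tert-butyldimethylsilyl)oxy]-1-[(4-methoxybenzyl)oxy]-3,7-dimethyldodeca-2,6-dien-10-yn-4-yl]oxy}dimethylsilane | CC(C)(C)[Si](C)(C)OCC#CCC/C(C)=C/C[C@H](O[Si](C)(C)C(C)(C)C)/C(C)=C/COCc1ccc(OC)cc1 | intermediate
19 | tert-butyl{[(2E,4S)-5-[(2R,3R)-3-{5-[(tert-butyldimethylsilyl)oxy]pent-3-yn-1-yl}-3-methyloxiran-2-yl]-1-[(4-methoxybenzyl)oxy]-3-methylpent-2-en-4-yl]oxy}dimethylsilane | CC(C)(C)[Si](C)(C)OCC#CCC[C@@]1(C)O[C@@H]1C[C@H](O[Si](C)(C)C(C)(C)C)/C(C)=C/COCc1ccc(OC)cc1 | intermediate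
20 | (2E,4S)-4-[(tert-butyldimethylsilyl)oxy]-5-[(2R,3R)-3-{5-[(tert-butyldimethylsilyl)oxy]pent-3-yn-1-yl}-3-methyloxiran-2-yl]-3-methylpent-2-en-1-ol | CC(C)(C)[Si](C)(C)OCC#CCC[C@@]1(C)O[C@@H]1C[C@H](O[Si](C)(C)C(C)(C)C)/C(C)=C/CO | intermediate
21 | (2E,4S)-4-[(tert-butyldimethylsilyl)oxy]-5-[(2R,3R)-3-{5-[(tert-butyldimethylsilyl)oxy]pent-3-yn-1-yl}-3-methyloxiran-2-yl]-3-methylpent-2-enal | CC(C)(C)[Si](C)(C)OCC#CCC[C@@]1(C)O[C@@H]1C[C@H](O[Si](C)(C)C(C)(C)C)/C(C)=C/C=O | intermediate
22 | nickeladihydrofuran (Ni bonded to O6 and C11, ten-membered ring closed) with PCy3 ligand | CC(C)(C)[Si](C)(C)OCC1=C2CC[C@@]3(C)O[C@@H]3C[C@H](O[Si](C)(C)C(C)(C)C)/C(C)=C/[C@H]2O[Ni]1.C1CCC(CC1)P(C1CCCCC1)C1CCCCC1 | intermediate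
23 | (1R,3S,6R,10R,4E)-3,13-bis[(tert-butyldimethylsilyl)oxy]-1,10-epoxygermacra-4,7(11)-dien-12,6-olide | CC(C)(C)[Si](C)(C)OCC1=C2CC[C@@]3(C)O[C@@H]3C[C@H](O[Si](C)(C)C(C)(C)C)/C(C)=C/[C@H]2OC1=O | intermediate
24 | (1R,3S,6R,10R,4E)-1,10-epoxy-3,13-dihydroxygermacra-4,7(11)-dien-12,6-olide | OCC1=C2CC[C@@]3(C)O[C@@H]3C[C@H](O)/C(C)=C/[C@H]2OC1=O | intermediate
25 | (1R,3S,6R,10R,4E)-3,13-diacetoxy-1,10-epoxygermacra-4,7(11)-dien-12,6-olide | CC(=O)OCC1=C2CC[C@@]3(C)O[C@@H]3C[C@H](OC(C)=O)/C(C)=C/[C@H]2OC1=O | target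

**Count**

Total steps: 14. Longest linear sequence: 12 steps (steps 1–5 and 8–14); steps 6–7 make the second coupling partner.

**Steps most likely to fail**

1. Step 12 (bears the label). What may go wrong: oxidative cyclization in the endo sense or between two molecules instead of the ten-membered exo closure, attack on the wrong face of the C6 carbonyl, or opening of the epoxide at nickel.
Fallback with known chemistry, setting out from vinyl iodide 11 and coming back at macrocycle 23; it forms C6–C7 and the lactone C–O bond on a chain that already carries C12. Negishi coupling of 11 with (3-ethoxy-3-oxopropyl)zinc bromide (Pd(dppf)Cl2, THF) should give the ethyl dienoate F1. Crossed Claisen condensation of F1 with the lithium enolate of methyl 3-[(tert-butyldimethylsilyl)oxy]propanoate (LiN(iPr)2, THF, −78 °C) gives the β-keto ester F2. Trapping of its chelated sodium enolate (NaH, PhNTf2) gives the (Z)-enol triflate F3, the only isomer able to lactonize later. Shi epoxidation as in step 9 gives the epoxide F4, DDQ gives the allylic alcohol F5 and MnO2 gives the enal F6. An intramolecular Nozaki–Hiyama–Kishi reaction (CrCl2, cat. NiCl2, DMF, high dilution) then closes the ten-membered ring at C6–C7, and the chromium alkoxide lactonizes onto the cis ester to give 23.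

2. Step 8. What may go wrong: slow or incomplete zinc insertion, protodemetalation or β-hydride elimination of the homopropargylic organometallic, so that the two chain pieces are not joined efficiently.
Fallback with reversed roles of the partners, setting out from 11 and 16 and coming back at 18. Iodine–lithium exchange on 11 (t-BuLi, Et2O, −78 °C) gives the alkenyllithium F7, and ZnCl2 converts it to the alkenylzinc chloride F8. F8 is then coupled with the primary alkyl iodide 16 under conditions for unactivated alkyl electrophiles (Pd2(dba)3, PCyp3, N-methylimidazole, THF/NMP, 80 °C).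

3. Step 2. What may go wrong: insufficient enantioface discrimination with the α-branched enal, so that C3, which controls C6 later, is not set cleanly.
Fallback by resolution, setting out from 3 and coming back at 6. Barbier propargylation (Zn, propargyl bromide, THF/aq. NH4Cl) gives the racemic alcohol F9. A lipase-mediated kinetic resolution (lipase from Burkholderia cepacia, vinyl acetate, MTBE, 30 °C) should, by the empirical rule for secondary alcohols, acylate the (4R)-enantiomer to the (R)-acetate F10 and leave (4S)-alcohol 6 for separation.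

**Further compounds**

F1 | step 12 | ethyl (4E,7S,8E)-7-[(tert-butyldimethylsilyl)oxy]-10-[(4-methoxybenzyl)oxy]-4,8-dimethyldeca-4,8-dienoate | CCOC(=O)CC/C(C)=C/C[C@H](O[Si](C)(C)C(C)(C)C)/C(C)=C/COCc1ccc(OC)cc1
F2 | step 12 | methyl (6E,9S,10E)-9-[(tert-butyldimethylsilyl)oxy]-2-{[(tert-butyldimethylsilyl)oxy]methyl}-12-[(4-methoxybenzyl)oxy]-6,10-dimethyl-3-oxododeca-6,10-dienoate (both C2 epimers) | COC(=O)C(CO[Si](C)(C)C(C)(C)C)C(=O)CC/C(C)=C/C[C@H](O[Si](C)(C)C(C)(C)C)/C(C)=C/COCc1ccc(OC)cc1
F3 | step 12 | methyl (2Z,6E,9S,10E)-9-[(tert-butyldimethylsilyl)oxy]-2-{[(tert-butyldimethylsilyl)oxy]methyl}-12-[(4-methoxybenzyl)oxy]-6,10-dimethyl-3-[(trifluoromethanesulfonyl)oxy]dodeca-2,6,10-trienoate | COC(=O)/C(CO[Si](C)(C)C(C)(C)C)=C(\OS(=O)(=O)C(F)(F)F)CC/C(C)=C/C[C@H](O[Si](C)(C)C(C)(C)C)/C(C)=C/COCc1ccc(OC)cc1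
F4 | step 12 | (6R,7R)-6,7-epoxide of F3 | COC(=O)/C(CO[Si](C)(C)C(C)(C)C)=C(\OS(=O)(=O)C(F)(F)F)CC[C@@]1(C)O[C@@H]1C[C@H](O[Si](C)(C)C(C)(C)C)/C(C)=C/COCc1ccc(OC)cc1
F5 | step 12 | primary allylic alcohol from F4 (4-methoxybenzyl group removed) | COC(=O)/C(CO[Si](C)(C)C(C)(C)C)=C(\OS(=O)(=O)C(F)(F)F)CC[C@@]1(C)O[C@@H]1C[C@H](O[Si](C)(C)C(C)(C)C)/C(C)=C/CO
F6 | step 12 | enal from F5 (enol triflate, methyl ester, epoxide and aldehyde in one chain) | COC(=O)/C(CO[Si](C)(C)C(C)(C)C)=C(\OS(=O)(=O)C(F)(F)F)CC[C@@]1(C)O[C@@H]1C[C@H](O[Si](C)(C)C(C)(C)C)/C(C)=C/C=O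
F7 | step 8 | (E)-alkenyllithium from 11 | C/C([Li])=C\C[C@H](O[Si](C)(C)C(C)(C)C)/C(C)=C/COCc1ccc(OC)cc1
F8 | step 8 | (E)-alkenylzinc chloride from 11 | C/C([Zn]Cl)=C\C[C@H](O[Si](C)(C)C(C)(C)C)/C(C)=C/COCc1ccc(OC)cc1
F9 | step 2 | racemic (2E)-1-[(4-methoxybenzyl)oxy]-3-methylhept-2-en-6-yn-4-ol | C#CCC(O)/C(C)=C/COCc1ccc(OC)cc1
F10 | step 2 | (2E,4R)-1-[(4-methoxybenzyl)oxy]-3-methylhept-2-en-6-yn-4-yl acetate | C#CC[C@@H](OC(C)=O)/C(C)=C/COCc1ccc(OC)cc1
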